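## Retrosynthetic overview

1. The last bond made is the C7–CH2–C3' bridge. It comes from a three-component coupling of the (R)-dihydrobenzofuran core, an iminium CH2 source and the 4-hydroxy-2-pyrone.
2. The C2–O bond and the stereocentre come from a palladium-catalysed asymmetric allylic etherification. A racemic allylic nitro group is the leaving group, and both enantiomers converge on one product.
3. The key bond is C2–C3. The O–C7a / C2–O relationship is 1,4 (dissonant), so C3 (quinone methide CH2) and C2 (future C–O carbon) are both natural acceptors. C2 is therefore introduced as a donor, the 2-methylallyl nitronate, an acyl-anion-type d1 synthon that is later turned back into an acceptor.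
4. The quinone methide comes from phlorisobutyrophenone (phloroglucinol + isobutyryl chloride) through an in situ Mannich base. The nitro reagent comes from methallyl bromide, and the pyrone from pentan-3-one + malonyl dichloride.
5. Ring order: the benzene ring is bought, the pyrone ring is built on a side branch, the dihydrofuran ring is closed in the main line, and the two halves are bridged last.

Assumption: the SMILES stereocentre reads as (2R), and the (R,R) Trost ligand is taken to give (2R) by analogy with cyclisation of (E)-4-(2-hydroxyaryl)-2-methylbut-2-enyl carbonates, to be confirmed by chiral HPLC and rotation on the cyclised benzofuran (the antipodal ligand is equally available).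

## Route

Step 1
Reactants: 1 phloroglucinol (benzene-1,3,5-triol, anhydrous); 2 isobutyryl chloride (2-methylpropanoyl chloride)
Product: 3 phlorisobutyrophenone [2-methyl-1-(2,4,6-trihydroxyphenyl)propan-1-one]
Conditions: AlCl3 (3.5 equiv), CH2Cl2/MeNO2, 0 to 40 °C; ice/aq HCl
Reagents that add atoms: none
Why: Friedel–Crafts C-acylation of the very electron-rich triol stops after one acylation because the chelated aryl ketone deactivates the ring, and no stereocentre is formed.

Step 2
Reactants: 4 3-bromo-2-methylprop-1-ene (methallyl bromide)
Product: 5 2-methyl-3-nitroprop-1-ene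
Conditions: AgNO2 (1.3 equiv), Et2O, 0 °C to rt, dark; filter, distil
Reagents that add atoms: AgNO2, [Ag+].[O-]N=O
Why: Victor Meyer reaction, in which silver-assisted substitution of a primary allylic bromide by ambident nitrite occurs mainly at nitrogen in ether, giving a nitro compound whose doubly activated CH2 can be deprotonated by an amine in the presence of free phenols.

Step 3
Reactants: 3 phlorisobutyrophenone; 6 N,N-dimethylmethyleneiminium iodide (Eschenmoser's salt); 5 2-methyl-3-nitroprop-1-ene
Product: 10 (±)-2-methyl-1-[2,4,6-trihydroxy-3-(3-methyl-2-nitrobut-3-en-1-yl)phenyl]propan-1-one, via Mannich base hydroiodide 7 (not isolated), via ortho-quinone methide 8 (not isolated), via triethylammonium 2-methylallyl nitronate 9 (not isolated)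
Conditions: 6 (1.0 equiv), MeCN, 0 °C to rt, 1 h; then 5 (4 equiv), Et3N (1.5 equiv), 60 °C, 3 h; cold aq NaH2PO4; chromatography (all excess 5 removed)
Reagents that add atoms: none
Why: Proposed new method: after a Mannich aminomethylation, Et3N frees the base, which expels Me2NH to give quinone methide 8, and the soft nitronate 9, a donor at the carbon that will become the C2–O carbon, adds through its α-carbon to the acceptor CH2 of 8, so that two natively electrophilic carbons are joined with rearomatisation as driving force and kinetic α-protonation keeps the alkene deconjugated; the closest known reaction types are the alkylation of nitronates by phenolic Mannich bases or gramine (Michael addition to a quinone methide) and the α-selective Michael and Henry reactions of allylic nitronates, and the new stereocentre is formed racemic because it is reset in step 4.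

Step 4
Reactants: 10 (±)-allylic nitro compound
Product: 11 1-[(2R)-4,6-dihydroxy-2-(prop-1-en-2-yl)-2,3-dihydro-1-benzofuran-5-yl]-2-methylpropan-1-one
Conditions: Pd2(dba)3·CHCl3 (2.5 mol %), (R,R)-DACH-phenyl Trost ligand [(1R,2R)-N,N'-bis(2-diphenylphosphinobenzoyl)cyclohexane-1,2-diamine, 7.5 mol %], Et3N (1.5 equiv), degassed THF (0.02 M), 40 °C; pH 7 buffer wash
Reagents that add atoms: none
Why: Proposed new method: zerovalent palladium ionises the allylic C–NO2 bond (Tsuji–Trost substitution of allylic nitro compounds is known with achiral phosphines) to the same 1-(arylmethyl)-2-methylallyl palladium species that the Trost asymmetric allylic alkylation of the corresponding primary carbonates passes through, its two faces exchange by π-σ-π slippage at the unsubstituted CH2 terminus so that both enantiomers of 10 converge (dynamic kinetic asymmetric transformation), and the more acidic, non-chelated 4-OH para to the acyl group closes the ring 5-exo inside the pocket of the (R,R) ligand to set C2 as (R), while Et3N keeps the departing nitrite as a harmless salt.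

Step 5
Reactants: 12 pentan-3-one
Product: 13 (Z)-trimethyl(pent-2-en-3-yloxy)silane (Z major)
Conditions: TMSCl (1.2 equiv), Et3N (1.5 equiv), DMF, 90 °C; pentane extraction, distil
Reagents that add atoms: chlorotrimethylsilane (TMSCl), C[Si](C)(C)Cl
Why: Thermodynamic silyl enol ether formation (House conditions) on a symmetrical ketone can give only one regioisomer, and the alkene geometry is irrelevant because it is lost in step 6.

Step 6
Reactants: 13 silyl enol ether; 14 malonyl dichloride (propanedioyl dichloride)
Product: 16 6-ethyl-4-hydroxy-5-methyl-2H-pyran-2-one, via 4-methyl-3,5-dioxoheptanoyl chloride 15 (not isolated)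
Conditions: Et2O, −78 °C to rt
Reagents that add atoms: none
Why: Effenberger-type 4-hydroxy-2-pyrone synthesis, in which C-acylation of the enol silane by one acyl chloride gives 15 and the enol of its C5 ketone is then O-acylated intramolecularly by the second acyl chloride, followed by tautomerisation to the stable hydroxypyrone.

Step 7
Reactants: 16 pyrone; 6 N,N-dimethylmethyleneiminium iodide; 11 (R)-dihydrobenzofuran
Product: 19 6-ethyl-4-hydroxy-3-{[(2R)-4,6-dihydroxy-5-(2-methylpropanoyl)-2-(prop-1-en-2-yl)-2,3-dihydro-1-benzofuran-7-yl]methyl}-5-methyl-2H-pyran-2-one (CNP0206652.1), via pyrone Mannich base hydroiodide 17 (not isolated), via 3-methylidenepyran-2,4-dione 18 (not isolated)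
Conditions: 16 and 6 (1.1 equiv each), MeCN, rt, 30 min; then 11 (1.0 equiv), 50 °C
Reagents that add atoms: none
Why: Mannich reaction, amine elimination and Michael addition in one flask (carba-Betti-type methylene coupling), in which 16 is first fully converted into 17 to suppress pyrone homodimer, 17 loses Me2NH to the strongly electrophilic 18, and the only free aromatic position of 11 (C7) adds to it under nearly neutral conditions that leave the isopropenyl group and the C2 stereocentre untouched.

## Compound list

1 | phloroglucinol (benzene-1,3,5-triol) | Oc1cc(O)cc(O)c1 | starting material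
2 | isobutyryl chloride | CC(C)C(=O)Cl | starting material
3 | phlorisobutyrophenone, 2-methyl-1-(2,4,6-trihydroxyphenyl)propan-1-one | CC(C)C(=O)c1c(O)cc(O)cc1O | intermediate
4 | 3-bromo-2-methylprop-1-ene | C=C(C)CBr | starting material
5 | 2-methyl-3-nitroprop-1-ene | C=C(C)C[N+](=O)[O-] | intermediate
6 | N,N-dimethylmethyleneiminium iodide (Eschenmoser's salt) | C=[N+](C)C.[I-] | starting material
7 | N,N-dimethyl-1-[2,4,6-trihydroxy-3-(2-methylpropanoyl)phenyl]methanaminium iodide | CC(C)C(=O)c1c(O)cc(O)c(C[NH+](C)C)c1O.[I-] | intermediate (not isolated)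
8 | 3,5-dihydroxy-6-methylidene-4-(2-methylpropanoyl)cyclohexa-2,4-dien-1-one | C=C1C(=O)C=C(O)C(C(=O)C(C)C)=C1O | intermediate (not isolated)
9 | triethylammonium 2-methylallyl nitronate | C=C(C)C=[N+]([O-])[O-].CC[NH+](CC)CC | intermediate (not isolated)
10 | (±)-2-methyl-1-[2,4,6-trihydroxy-3-(3-methyl-2-nitrobut-3-en-1-yl)phenyl]propan-1-one (racemic) | C=C(C)C(Cc1c(O)cc(O)c(C(=O)C(C)C)c1O)[N+](=O)[O-] | intermediate
11 | 1-[(2R)-4,6-dihydroxy-2-(prop-1-en-2-yl)-2,3-dihydro-1-benzofuran-5-yl]-2-methylpropan-1-one | C=C(C)[C@H]1Cc2c(O)c(C(=O)C(C)C)c(O)cc2O1 | intermediate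
12 | pentan-3-one | CCC(=O)CC | starting material
13 | (Z)-trimethyl(pent-2-en-3-yloxy)silane | C/C=C(\O[Si](C)(C)C)CC | intermediate
14 | malonyl dichloride | O=C(Cl)CC(=O)Cl | starting material
15 | 4-methyl-3,5-dioxoheptanoyl chloride (racemic, labile centre) | CCC(=O)C(C)C(=O)CC(=O)Cl | intermediate (not isolated)
16 | 6-ethyl-4-hydroxy-5-methyl-2H-pyran-2-one | CCc1oc(=O)cc(O)c1C | intermediate
17 | 1-(6-ethyl-4-hydroxy-5-methyl-2-oxo-2H-pyran-3-yl)-N,N-dimethylmethanaminium iodide | CCc1oc(=O)c(C[NH+](C)C)c(O)c1C.[I-] | intermediate (not isolated)
18 | 6-ethyl-5-methyl-3-methylidene-2H-pyran-2,4(3H)-dione | CCC1=C(C)C(=O)C(=C)C(=O)O1 | intermediate (not isolated)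
19 | CNP0206652.1, (2R) enantiomer | C=C(C)[C@H]1Cc2c(O)c(C(=O)C(C)C)c(O)c(Cc3c(O)c(C)c(CC)oc3=O)c2O1 | target

## Step count

- Total step count: 7.
- Longest linear sequence: 4 steps (steps 1, 3, 4, 7; 1 → 3 → 10 → 11 → 19).

## Steps most likely to fail, with fallbacks

**Step 3.**
- Quinone methide 8 can be captured by the free ring C–H of another phloroglucinol unit, giving methylene-bridged oligomers.
- Some bis-aminomethylation is likely.
- The nitronate could react twice, or through its γ-carbon.

The fallback sets out from 5, with 3 as partner, and comes back at 10. It moves the reversed polarity one bond over. Compound 5 is hydroxymethylated at its α-carbon with aqueous formaldehyde and catalytic Et3N (Henry reaction) to 3-methyl-2-nitrobut-3-en-1-ol F1. This is acetylated (Ac2O, catalytic TsOH) to 3-methyl-2-nitrobut-3-en-1-yl acetate F2. Slow addition of F2 to 3 (2 equiv) and NaHCO3 in aqueous MeCN releases 3-methyl-2-nitrobuta-1,3-diene F3 by loss of acetic acid. The ring carbon of 3 then adds to the CH2 terminus of the diene in a Friedel–Crafts-type Michael addition. Here the nitroalkene acts as an α-carbonyl cation (enolonium) equivalent, so two natively nucleophilic carbons are joined: the phloroglucinol carbon and the carbon α to C2. α-Protonation of the resulting nitronate gives 10. No quinone methide is involved, so bridged oligomers cannot form.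

**Step 4.**
- Ionisation of the nitro group may be slow with the bulky ligand, because the nitronate of 10 is an unreactive resting state.
- A syn/anti mixture of allyl complexes may lower the ee.
- The 2-OH may compete with the 4-OH in ring closure.
- Product 11 may be re-ionised.

The fallback sets out from 10 and comes back at 11. It uses the nitro group as a true acyl anion equivalent. A McMurry-type reductive Nef reaction (NaOMe, then TiCl3 in NH4OAc buffer) gives 2-methyl-1-[2,4,6-trihydroxy-3-(3-methyl-2-oxobut-3-en-1-yl)phenyl]propan-1-one F4. Corey–Bakshi–Shibata reduction follows, with (R)-Me-CBS oxazaborolidine and BH3·SMe2 (extra borane for the phenols). The branched alkenyl group acts as the large substituent, and the chelated aryl ketone stays inert. The product is 1-{2,4,6-trihydroxy-3-[(2S)-2-hydroxy-3-methylbut-3-en-1-yl]phenyl}-2-methylpropan-1-one F5. Mitsunobu cyclodehydration (PPh3, DIAD, THF, 0 °C) through the acidic 4-OH proceeds with inversion and gives (2R)-11.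

**Step 7.**
- The pyrone can form a methylene-bridged homodimer.
- The bridge may scramble by retro-Michael reaction.
- C7 of 11 may be too weak a nucleophile.

The fallback sets out from 11 and comes back at 19, with the donor and acceptor roles exchanged. Compound 11 is aminomethylated with aqueous formaldehyde and Me2NH in EtOH to the isolable 1-[(2R)-7-[(dimethylamino)methyl]-4,6-dihydroxy-2-(prop-1-en-2-yl)-2,3-dihydro-1-benzofuran-5-yl]-2-methylpropan-1-one F6. Heating F6 with 16 (3 equiv) in dioxane at 80 °C expels Me2NH. This gives (2R)-4-hydroxy-7-methylidene-5-(2-methylpropanoyl)-2-(prop-1-en-2-yl)-2,3-dihydro-1-benzofuran-6(7H)-one F7. C3 of the pyrone, now the nucleophile, traps F7 to give 19. No pyrone-derived methylene acceptor is present, so the homodimer cannot form.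

## Further compounds

F1 | step 3 | 3-methyl-2-nitrobut-3-en-1-ol (racemic) | C=C(C)C(CO)[N+](=O)[O-]
F2 | step 3 | 3-methyl-2-nitrobut-3-en-1-yl acetate (racemic) | C=C(C)C(COC(C)=O)[N+](=O)[O-]
F3 | step 3 | 3-methyl-2-nitrobuta-1,3-diene | C=C(C)C(=C)[N+](=O)[O-]
F4 | step 4 | 2-methyl-1-[2,4,6-trihydroxy-3-(3-methyl-2-oxobut-3-en-1-yl)phenyl]propan-1-one | C=C(C)C(=O)Cc1c(O)cc(O)c(C(=O)C(C)C)c1O
F5 | step 4 | 1-{2,4,6-trihydroxy-3-[(2S)-2-hydroxy-3-methylbut-3-en-1-yl]phenyl}-2-methylpropan-1-one | C=C(C)[C@@H](O)Cc1c(O)cc(O)c(C(=O)C(C)C)c1O
F6 | step 7 | 1-[(2R)-7-[(dimethylamino)methyl]-4,6-dihydroxy-2-(prop-1-en-2-yl)-2,3-dihydro-1-benzofuran-5-yl]-2-methylpropan-1-one | C=C(C)[C@H]1Cc2c(O)c(C(=O)C(C)C)c(O)c(CN(C)C)c2O1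
F7 | step 7 | (2R)-4-hydroxy-7-methylidene-5-(2-methylpropanoyl)-2-(prop-1-en-2-yl)-2,3-dihydro-1-benzofuran-6(7H)-one | C=C(C)[C@H]1CC2=C(O1)C(=C)C(=O)C(C(=O)C(C)C)=C2O
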